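**Plan**

- Retrosynthesis: the oxolane is cut at O1f–C2f (benzylic ether closure) and at C2f–C3f (aldol); the tetralin is cut at C1–C2 and C3–C4 ((4+2) cycloaddition); the diarylmethane is cut at C1–C8a (Suzuki–Miyaura coupling); the biaryl bond is bought with divanillin.
- Enabling feature: the saturated tetralin ring C1–C4 with benzo ring A is the adduct of an o-quinodimethane C4=C4a–C8a=C1 (ring C on C1) and a C2=C3 alkene in which C3 already carries its oxygen and its carboxyl-level CH2OH carbon, and C2 its CH2O carbon.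
- Forward, part 1: one divanillin arm becomes a benzylic bromide and is coupled with the formylarylboronate from 6-bromovanillin; a photoenolisation/(4+2) reaction with a malic-acid-derived alkylidene dioxolanone closes the tetralin carbocycle (first ring).
- Forward, part 2: the C4 hydroxyl is removed, the ring B aldehyde is freed and extended by a syn-aldol with a second malic-derived fragment (C3f–C5f and ring D); one LiAlH4 reduction frees seven alcohols, acid closes the oxolane (second ring), and hydrogenolysis frees the phenols.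
- Stereochemistry: the (S)-acetal of the dienophile, from (S)-malic acid, fixes C1, C2 and C3; the same malic acetal, benzylated with retention, gives C4f; (S)-4-benzyloxazolidinone fixes C3f (and C2f), and C2f re-forms trans to C3f in the ring closure.

Key step: step 12

Remark: divanillin and 3-(benzyloxy)-4-methoxybenzyl alcohol are taken as catalogue compounds; locants are C1–C4, C4a, C8a for the tetralin (ring A its benzo ring), O1f and C2f–C5f for the oxolane, ring C for the biaryl ring on C1, ring B for the biaryl ring on C2f, and ring D for the isovanillyl ring.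

**Route**

Step 1
Reactants: 1 divanillin
Product: 2 6,6'-bis(benzyloxy)-5,5'-dimethoxybiphenyl-3,3'-dicarbaldehyde
Conditions: BnBr, K2CO3, DMF, 60 °C
Reagents that add atoms: benzyl bromide, BrCc1ccccc1
Why: Williamson ether synthesis on both phenols should proceed cleanly because the aldehydes are inert to carbonate, and the benzyl ethers then last until the final hydrogenolysis.

Step 2
Reactants: 2 dibenzyl dialdehyde
Product: 3 6,6'-bis(benzyloxy)-3'-(1,3-dioxolan-2-yl)-5,5'-dimethoxybiphenyl-3-carbaldehyde
Conditions: HOCH2CH2OH (1 equiv), PPTS (cat.), toluene, reflux (Dean–Stark), stopped at partial conversion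
Reagents that add atoms: ethylene glycol, OCCO
Why: Acid-catalysed acetalisation of one of two equivalent aldehydes is statistical, so 3 should be separated by chromatography and recovered 2 and hydrolysed bis-acetal recycled.

Step 3
Reactants: 3 mono-dioxolane aldehyde
Product: 4 [6,6'-bis(benzyloxy)-3'-(1,3-dioxolan-2-yl)-5,5'-dimethoxybiphenyl-3-yl]methanol
Conditions: NaBH4, MeOH/THF, 0 °C
Reagents that add atoms: none
Why: Borohydride reduction of the remaining aldehyde should be chemoselective because the dioxolane and the aryl ethers are inert to hydride.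

Step 4
Reactants: 4 benzylic alcohol
Product: 5 2-[6,6'-bis(benzyloxy)-3'-(bromomethyl)-5,5'-dimethoxybiphenyl-3-yl]-1,3-dioxolane
Conditions: CBr4, PPh3, 2,6-lutidine, CH2Cl2, 0 °C
Reagents that add atoms: carbon tetrabromide, BrC(Br)(Br)Br
Why: The Appel reaction converts the benzylic alcohol into the bromide under buffered, non-acidic conditions that spare the dioxolane, and the reactive 4-alkoxybenzyl bromide should be used without storage.

Step 5
Reactants: 6 6-bromovanillin
Product: 7 4-(benzyloxy)-2-bromo-5-methoxybenzaldehyde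
Conditions: BnBr, K2CO3, DMF, rt
Reagents that add atoms: benzyl bromide, BrCc1ccccc1
Why: Williamson ether synthesis of the phenol should be straightforward and gives the same phenol protection as on the biaryl.

Step 6
Reactants: 7 aryl bromide
Product: 8 4-(benzyloxy)-5-methoxy-2-(4,4,5,5-tetramethyl-1,3,2-dioxaborolan-2-yl)benzaldehyde
Conditions: B2pin2, PdCl2(dppf) (cat.), KOAc, 1,4-dioxane, 85 °C
Reagents that add atoms: bis(pinacolato)diboron, CC1(C)OB(OC1(C)C)B1OC(C)(C)C(C)(C)O1
Why: Miyaura borylation with KOAc as a weak base tolerates the ortho aldehyde and should give the pinacol boronate.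

Step 7
Reactants: 5 benzylic bromide; 8 formylarylboronate
Product: 9 4-(benzyloxy)-2-{[6,6'-bis(benzyloxy)-3'-(1,3-dioxolan-2-yl)-5,5'-dimethoxybiphenyl-3-yl]methyl}-5-methoxybenzaldehyde
Conditions: PdCl2(dppf) (cat.), K2CO3, THF/H2O, 65 °C
Reagents that add atoms: none
Why: Suzuki–Miyaura coupling of a benzylic bromide with an arylboronate forms the diarylmethane C(sp3)–C(sp2) bond (C1–C8a) without touching aldehyde or acetal, and it places the doubly benzylic CH2 ortho to the formyl group as photoenolisation requires.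

Step 8
Reactants: 10 (S)-malic acid; 11 pivalaldehyde
Product: 12 [(2S,4S)-2-tert-butyl-5-oxo-1,3-dioxolan-4-yl]acetic acid
Conditions: TsOH (cat.), H2SO4 (cat.), pentane, reflux (Dean–Stark); crystallisation
Reagents that add atoms: none
Why: Acid-catalysed acetalisation of the α-hydroxy acid unit with removal of water gives the dioxolanone, whose acetal carbon is set cis to the side chain (2S) under thermodynamic control by the malic stereocentre, the minor trans isomer being removed by crystallisation.

Step 9
Reactants: 12 dioxolanone acid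
Product: 13 (2S,5S)-2-tert-butyl-5-(2-hydroxyethyl)-1,3-dioxolan-4-one
Conditions: BH3·SMe2, THF, 0 °C to rt
Reagents that add atoms: none
Why: Borane reduces a free carboxylic acid much faster than the lactone-type carbonyl, so this chemoselective reduction should give the primary alcohol with both stereocentres intact.

Step 10
Reactants: 13 hydroxyethyl dioxolanone
Product: 14 2-[(2S,4S)-2-tert-butyl-5-oxo-1,3-dioxolan-4-yl]ethyl pivalate
Conditions: PivCl, pyridine, DMAP (cat.), CH2Cl2, 0 °C
Reagents that add atoms: pivaloyl chloride, CC(C)(C)C(Cl)=O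
Why: DMAP-catalysed acylation caps the alcohol before it can translactonise onto the dioxolanone, and a pivalate, unlike a benzyl ether, offers no C–H bond that competes in the radical bromination of step 11.

Step 11
Reactants: 14 pivalate
Product: 16 (Z)-2-[(2S)-2-tert-butyl-5-oxo-1,3-dioxolan-4-ylidene]ethyl pivalate, via bromo-dioxolanone 15 (not isolated)
Conditions: NBS, AIBN (cat.), PhCF3, 80 °C; then Et3N, CH2Cl2, 0 °C to rt
Reagents that add atoms: none
Why: Wohl–Ziegler bromination should occur at the captodative C–H between ring oxygen and carbonyl and E2 dehydrobromination then gives the exocyclic alkene, the (Z) isomer (side chain syn to the ring oxygen, away from the carbonyl) being expected to predominate and to be separable from any (E) isomer, while the acetal stereocentre is untouched.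

Step 12
Reactants: 9 2-benzylbenzaldehyde; 16 (Z)-alkylidene dioxolanone
Product: 18 spiro-dioxolanone 4-hydroxytetralin adduct (1S,2S,3R,4R; acetal S), via photodienol 17 (not isolated)
Conditions: hν (365 nm), Ti(OiPr)4 (2 equiv), 16 (3 equiv), degassed toluene, rt
Reagents that add atoms: none
Why: Excitation of the aryl aldehyde of 9 and 1,5-hydrogen transfer from the diarylmethane CH2 should give the (E,E)-hydroxy-o-quinodimethane 17 with hydroxyl and aryl both outward, which Ti(OiPr)4 holds as a titanium dienolate that also binds the lactone carbonyl of 16; the closest known reaction type is the photoenolisation/Diels–Alder reaction of 2-benzylbenzaldehydes with acrylate-type dienophiles. The six-membered carbocycle closes by one suprafacial intermolecular (4+2) cycloaddition that forms C1–C2 and C3–C4 and makes C3 a spiro centre. Regiochemistry follows from the donor hydroxyl, whose terminus (C4) joins the captodative α-carbon (C3) while the aryl-bearing terminus (C1) joins the β-carbon (C2). C1 and C4 are set by the outward geometry of the dienol together with the titanium-bridged endo placement of the lactone carbonyl, the C2/C3 relationship by the (Z)-alkene, and the absolute sense of all four centres by approach of the diene to the alkene face anti to the tert-butyl group of the (S)-acetal. The step needs chemoselective excitation (secured by masking the ring B aldehyde as a dioxolane), endo over exo addition (secured by the titanium bridge against the exo bias of s-cis exocyclic dienophiles) and π-facial control (secured by the acetal).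

Step 13
Reactants: 18 adduct
Product: 19 O-(imidazol-1-ylthiocarbonyl) derivative of 18 at C4
Conditions: 1,1'-thiocarbonyldiimidazole, DMAP (cat.), ClCH2CH2Cl, 70 °C
Reagents that add atoms: 1,1'-thiocarbonyldiimidazole, S=C(n1ccnc1)n1ccnc1
Why: Thioacylation of the only free hydroxyl under neutral conditions (first half of a Barton–McCombie deoxygenation) avoids a C4 alkoxide, which could trigger retro-aldol cleavage of the C3–C4 bond next to the lactone carbonyl.

Step 14
Reactants: 19 thiocarbonylimidazolide
Product: 20 4-deoxy spiro-dioxolanone tetralin (1S,2S,3S; acetal S)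
Conditions: Bu3SnH, AIBN (cat.), toluene, 100 °C
Reagents that add atoms: none
Why: Barton–McCombie radical deoxygenation cleaves the benzylic C4–O bond through a benzylic radical that takes hydrogen from the stannane, and unlike ionic or catalytic hydrogenolysis it leaves the benzyl ethers, the dioxolane, both acyl groups and C1–C3 untouched.

Step 15
Reactants: 20 deoxygenated acetal
Product: 21 ring B aldehyde (dioxolane of 20 replaced by CHO)
Conditions: 1 M HCl, THF, rt
Reagents that add atoms: water, O
Why: Acid-catalysed hydrolysis of the aryl dioxolane, made labile by the para alkoxy group, should free the ring B aldehyde while the dioxolanone acylal and the pivalate resist dilute acid at room temperature.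

Step 16
Reactants: 22 3-(benzyloxy)-4-methoxybenzyl alcohol
Product: 23 3-(benzyloxy)-4-methoxybenzyl bromide
Conditions: PBr3, Et2O, 0 °C
Reagents that add atoms: phosphorus tribromide, BrP(Br)Br
Why: Bromination of the benzylic alcohol with PBr3 (SN2 on the phosphite ester) should give the electron-rich benzyl bromide, which is used freshly prepared.

Step 17
Reactants: 12 dioxolanone acid; 23 benzyl bromide
Product: 25 [(2S,4S)-4-{[3-(benzyloxy)-4-methoxyphenyl]methyl}-2-tert-butyl-5-oxo-1,3-dioxolan-4-yl]acetic acid, via dilithium enolate 24 (not isolated)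
Conditions: LiN(SiMe3)2 (2.2 equiv), THF, −78 °C; then 23, −78 to −20 °C; aq. HCl
Reagents that add atoms: none
Why: Enolate alkylation with self-regeneration of the stereocentre: the lactone enolate of dianion 24 is planar at the former carbinol carbon and should be benzylated on the face anti to the tert-butyl group of the retained (S)-acetal, so benzyl replaces hydrogen with retention and sets the quaternary carbon that becomes C4f.

Step 18
Reactants: 25 alkylated acid; 26 (S)-4-benzyl-1,3-oxazolidin-2-one
Product: 28 (S)-4-benzyl-3-{[(2S,4S)-4-{[3-(benzyloxy)-4-methoxyphenyl]methyl}-2-tert-butyl-5-oxo-1,3-dioxolan-4-yl]acetyl}-1,3-oxazolidin-2-one, via mixed pivalic anhydride 27 (not isolated)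
Conditions: PivCl, Et3N, THF, −20 °C; then LiCl, 26, rt
Reagents that add atoms: none
Why: N-Acylation of the oxazolidinone through the mixed pivalic anhydride should occur at the less hindered CH2–C=O carbonyl of 27, with no stereocentre involved.

Step 19
Reactants: 28 imide; 21 ring B aldehyde
Product: 30 syn-aldol adduct (C2f S, C3f R), via dibutylboron enolate 29 (not isolated)
Conditions: Bu2BOTf, iPr2NEt, CH2Cl2, 0 °C; then 21, −78 to 0 °C; pH 7 buffer, MeOH, H2O2, 0 °C
Reagents that add atoms: none
Why: Evans syn-aldol reaction: the (Z)-boron enolate 29 should add to the aldehyde through a closed chair transition state on the enolate face turned away from the benzyl group of the (S)-auxiliary, which sets C3f (R) and C2f (S) independently of the neighbouring quaternary centre, while the two dioxolanones serve as spectator protecting groups.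

Step 20
Reactants: 30 aldol adduct
Product: 31 heptaol
Conditions: LiAlH4, THF, 0 °C to rt; aq. potassium sodium tartrate
Reagents that add atoms: none
Why: Exhaustive LiAlH4 reduction removes the auxiliary reductively (C3f CH2OH), reduces both dioxolanones to a tertiary alcohol plus a CH2OH (the acetal carbon leaving as neopentyl alcohol) and cleaves the pivalate, so seven hydroxyls are freed without touching a stereocentre, and any adduct that has translactonised through its C2f hydroxyl converges on the same product.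

Step 21
Reactants: 31 heptaol
Product: 32 tetra-O-benzyl ether of the target (oxolane 2S,3R,4S)
Conditions: CSA (cat.), CH2Cl2/THF, 0 °C
Reagents that add atoms: none
Why: Acid-catalysed intramolecular etherification: the 4-alkoxybenzylic C2f hydroxyl ionises selectively and the cation is captured 5-exo by the C5f hydroxyl (the other hydroxyls would give four-membered or large rings), the aryl group settling trans to the C3f CH2OH so that C2f (S) is re-formed, and catalytic acid at 0 °C with early quenching should outrun Friedel–Crafts closure onto ring D.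

Step 22
Reactants: 32 tetrabenzyl ether
Product: 33 target
Conditions: H2 (1 atm), Pd/C, EtOAc/MeOH, rt
Reagents that add atoms: none
Why: Catalytic hydrogenolysis of the four aryl benzyl ethers in neutral solvent should leave the benzylic C–O bond of the oxolane, the tetralin and all stereocentres unchanged if stopped once four equivalents of hydrogen are taken up.

**Compound list**

1 | divanillin (6,6'-dihydroxy-5,5'-dimethoxybiphenyl-3,3'-dicarbaldehyde) | COc1cc(C=O)cc(-c2cc(C=O)cc(OC)c2O)c1O | starting material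
2 | 6,6'-bis(benzyloxy)-5,5'-dimethoxybiphenyl-3,3'-dicarbaldehyde | COc1cc(C=O)cc(-c2cc(C=O)cc(OC)c2OCc2ccccc2)c1OCc1ccccc1 | intermediate
3 | 6,6'-bis(benzyloxy)-3'-(1,3-dioxolan-2-yl)-5,5'-dimethoxybiphenyl-3-carbaldehyde | COc1cc(C=O)cc(-c2cc(C3OCCO3)cc(OC)c2OCc2ccccc2)c1OCc1ccccc1 | intermediate
4 | [6,6'-bis(benzyloxy)-3'-(1,3-dioxolan-2-yl)-5,5'-dimethoxybiphenyl-3-yl]methanol | COc1cc(CO)cc(-c2cc(C3OCCO3)cc(OC)c2OCc2ccccc2)c1OCc1ccccc1 | intermediate
5 | 2-[6,6'-bis(benzyloxy)-3'-(bromomethyl)-5,5'-dimethoxybiphenyl-3-yl]-1,3-dioxolane | COc1cc(CBr)cc(-c2cc(C3OCCO3)cc(OC)c2OCc2ccccc2)c1OCc1ccccc1 | intermediate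
6 | 6-bromovanillin (2-bromo-4-hydroxy-5-methoxybenzaldehyde) | COc1cc(C=O)c(Br)cc1O | starting material
7 | 4-(benzyloxy)-2-bromo-5-methoxybenzaldehyde | COc1cc(C=O)c(Br)cc1OCc1ccccc1 | intermediate
8 | 4-(benzyloxy)-5-methoxy-2-(4,4,5,5-tetramethyl-1,3,2-dioxaborolan-2-yl)benzaldehyde | COc1cc(C=O)c(B2OC(C)(C)C(C)(C)O2)cc1OCc1ccccc1 | intermediate
9 | 4-(benzyloxy)-2-{[6,6'-bis(benzyloxy)-3'-(1,3-dioxolan-2-yl)-5,5'-dimethoxybiphenyl-3-yl]methyl}-5-methoxybenzaldehyde | O=Cc1cc(OC)c(OCc2ccccc2)cc1Cc1cc(OC)c(OCc2ccccc2)c(c1)-c1cc(cc(OC)c1OCc1ccccc1)C1OCCO1 | intermediate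
10 | (S)-malic acid | OC(=O)C[C@@H](C(=O)O)O | starting material
11 | pivalaldehyde | CC(C)(C)C=O | starting material
12 | [(2S,4S)-2-tert-butyl-5-oxo-1,3-dioxolan-4-yl]acetic acid (tert-butyl cis to the side chain) | OC(=O)C[C@@H]1O[C@H](C(C)(C)C)OC1=O | intermediate
13 | (2S,5S)-2-tert-butyl-5-(2-hydroxyethyl)-1,3-dioxolan-4-one | OCC[C@@H]1O[C@H](C(C)(C)C)OC1=O | intermediate
14 | 2-[(2S,4S)-2-tert-butyl-5-oxo-1,3-dioxolan-4-yl]ethyl pivalate | CC(C)(C)C(=O)OCC[C@@H]1O[C@H](C(C)(C)C)OC1=O | intermediate
15 | 2-[(2R,4R)-4-bromo-2-tert-butyl-5-oxo-1,3-dioxolan-4-yl]ethyl pivalate (bromine trans to tert-butyl) | CC(C)(C)C(=O)OCC[C@]1(Br)O[C@H](C(C)(C)C)OC1=O | intermediate (not isolated)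
16 | (Z)-2-[(2S)-2-tert-butyl-5-oxo-1,3-dioxolan-4-ylidene]ethyl pivalate | O=C1O[C@@H](C(C)(C)C)O/C1=C\COC(=O)C(C)(C)C | intermediate
17 | (E,E)-hydroxy-o-quinodimethane from 9 (ring A dearomatised, exocyclic =CH–OH and =CH–aryl, hydroxyl and aryl outward) | O/C=C1\C=C(OC)C(OCc2ccccc2)=C/C1=C\c1cc(OC)c(OCc2ccccc2)c(c1)-c1cc(cc(OC)c1OCc1ccccc1)C1OCCO1 | intermediate (not isolated)
18 | (1S,2S,3R,4R)-1-[6,6'-bis(benzyloxy)-3'-(1,3-dioxolan-2-yl)-5,5'-dimethoxybiphenyl-3-yl]-7-(benzyloxy)-4-hydroxy-6-methoxy-2-(pivaloyloxymethyl)tetralin, C3 being the spiro carbon C5 of a (2S)-2-tert-butyl-1,3-dioxolan-4-one (ring oxygen and lactone carbonyl both on C3) | COc1cc(cc(c1OCc1ccccc1)-c1cc(cc(OC)c1OCc1ccccc1)[C@H]1c2cc(OCc3ccccc3)c(OC)cc2[C@@H](O)[C@]2(O[C@H](C(C)(C)C)OC2=O)[C@@H]1COC(=O)C(C)(C)C)C1OCCO1 | intermediate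
19 | C4 O-(imidazol-1-ylthiocarbonyl) derivative of 18 | COc1cc(cc(c1OCc1ccccc1)-c1cc(cc(OC)c1OCc1ccccc1)[C@H]1c2cc(OCc3ccccc3)c(OC)cc2[C@@H](OC(=S)n2ccnc2)[C@]2(O[C@H](C(C)(C)C)OC2=O)[C@@H]1COC(=O)C(C)(C)C)C1OCCO1 | intermediate
20 | 4-deoxy analogue of 18 (C4 is CH2; 1S,2S,3S; acetal S) | COc1cc(cc(c1OCc1ccccc1)-c1cc(cc(OC)c1OCc1ccccc1)[C@H]1c2cc(OCc3ccccc3)c(OC)cc2C[C@]2(O[C@H](C(C)(C)C)OC2=O)[C@@H]1COC(=O)C(C)(C)C)C1OCCO1 | intermediate
21 | ring B aldehyde (20 with the 1,3-dioxolan-2-yl group replaced by CHO) | COc1cc(C=O)cc(c1OCc1ccccc1)-c1cc(cc(OC)c1OCc1ccccc1)[C@H]1c2cc(OCc3ccccc3)c(OC)cc2C[C@]2(O[C@H](C(C)(C)C)OC2=O)[C@@H]1COC(=O)C(C)(C)C | intermediate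
22 | 3-(benzyloxy)-4-methoxybenzyl alcohol | COc1ccc(CO)cc1OCc1ccccc1 | starting material
23 | 3-(benzyloxy)-4-methoxybenzyl bromide | COc1ccc(CBr)cc1OCc1ccccc1 | intermediate
24 | dilithium salt of 12 (carboxylate and lactone enolate, acetal S) | [Li+].[Li+].[O-]C1=C(CC([O-])=O)O[C@H](C(C)(C)C)O1 | intermediate (not isolated)
25 | [(2S,4S)-4-{[3-(benzyloxy)-4-methoxyphenyl]methyl}-2-tert-butyl-5-oxo-1,3-dioxolan-4-yl]acetic acid (benzyl trans to tert-butyl) | OC(=O)C[C@]1(Cc2ccc(OC)c(OCc3ccccc3)c2)O[C@H](C(C)(C)C)OC1=O | intermediate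
26 | (S)-4-benzyl-1,3-oxazolidin-2-one | O=C1N[C@@H](Cc2ccccc2)CO1 | starting material
27 | mixed anhydride of 25 with pivalic acid | CC(C)(C)C(=O)OC(=O)C[C@]1(Cc2ccc(OC)c(OCc3ccccc3)c2)O[C@H](C(C)(C)C)OC1=O | intermediate (not isolated)
28 | (S)-4-benzyl-3-{[(2S,4S)-4-{[3-(benzyloxy)-4-methoxyphenyl]methyl}-2-tert-butyl-5-oxo-1,3-dioxolan-4-yl]acetyl}-1,3-oxazolidin-2-one | O=C1OC[C@H](Cc2ccccc2)N1C(=O)C[C@]1(Cc2ccc(OC)c(OCc3ccccc3)c2)O[C@H](C(C)(C)C)OC1=O | intermediate
29 | (Z)-dibutylboron enolate of 28 | CCCCB(CCCC)O/C(=C\[C@]1(Cc2ccc(OC)c(OCc3ccccc3)c2)O[C@H](C(C)(C)C)OC1=O)N1[C@@H](Cc2ccccc2)COC1=O | intermediate (not isolated)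
30 | syn-aldol adduct: (S)-4-benzyl-3-[(2R,3S)-3-aryl-3-hydroxy-2-{(2S,4S)-4-[3-(benzyloxy)-4-methoxybenzyl]-2-tert-butyl-5-oxo-1,3-dioxolan-4-yl}propanoyl]oxazolidin-2-one, aryl being ring B of 21 | COc1cc(cc(c1OCc1ccccc1)-c1cc(cc(OC)c1OCc1ccccc1)[C@H]1c2cc(OCc3ccccc3)c(OC)cc2C[C@]2(O[C@H](C(C)(C)C)OC2=O)[C@@H]1COC(=O)C(C)(C)C)[C@@H](O)[C@@H](C(=O)N1[C@@H](Cc2ccccc2)COC1=O)[C@]1(Cc2ccc(OC)c(OCc3ccccc3)c2)O[C@H](C(C)(C)C)OC1=O | intermediate
31 | heptaol: (1S,2R,3S)-1-aryl-3-[3-(benzyloxy)-4-methoxybenzyl]-2-(hydroxymethyl)butane-1,3,4-triol whose biaryl carries the (1S,2S,3S)-7-(benzyloxy)-3-hydroxy-2,3-bis(hydroxymethyl)-6-methoxytetralin-1-yl group | COc1cc(cc(c1OCc1ccccc1)-c1cc(cc(OC)c1OCc1ccccc1)[C@H]1c2cc(OCc3ccccc3)c(OC)cc2C[C@@](O)(CO)[C@@H]1CO)[C@@H](O)[C@@H](CO)[C@](O)(CO)Cc1ccc(OC)c(OCc2ccccc2)c1 | intermediate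
32 | tetra-O-benzyl ether of the target (all four phenols as benzyl ethers; oxolane 2S,3R,4S; tetralin 1S,2S,3S) | COc1ccc(C[C@@]2(O)CO[C@H](c3cc(OC)c(OCc4ccccc4)c(-c4cc([C@H]5c6cc(OCc7ccccc7)c(OC)cc6C[C@@](O)(CO)[C@@H]5CO)cc(OC)c4OCc4ccccc4)c3)[C@H]2CO)cc1OCc1ccccc1 | intermediate
33 | target: 6,6'-dihydroxy-5,5'-dimethoxybiphenyl bearing at C3 the (1S,2S,3S)-3,7-dihydroxy-2,3-bis(hydroxymethyl)-6-methoxytetralin-1-yl group and at C3' the (2S,3R,4S)-4-hydroxy-4-(3-hydroxy-4-methoxybenzyl)-3-(hydroxymethyl)oxolan-2-yl group | COc1ccc(C[C@@]2(O)CO[C@H](c3cc(OC)c(O)c(-c4cc([C@H]5c6cc(O)c(OC)cc6C[C@@](O)(CO)[C@@H]5CO)cc(OC)c4O)c3)[C@H]2CO)cc1O | target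

**Step count and risks**

Total: 22 steps. Longest linear sequence: 13 steps from divanillin (steps 1–4, 7, 12–15, 19–22).

Step 12 (key step). The photodienol can return to 9 by reverse hydrogen transfer faster than a trisubstituted dienophile intercepts it. Ti(OiPr)4 can slowly open the dioxolanone of 16 by isopropanolysis. Without a firm titanium bridge, the exo mode typical of s-cis exocyclic dienophiles can erode the C1/C4 configuration. Fallback: the dienol is stored and then released thermally. Irradiation of 9 in benzene saturated with sulfur dioxide should trap 17 by cheletropic addition as the hydroxy sulfone F1. Heating F1 with 16 in toluene at 80–110 °C over ZnO (to bind SO2) extrudes sulfur dioxide and regenerates 17 slowly in the presence of a high concentration of dienophile. With the dienol hydroxyl hydrogen-bonded to the lactone carbonyl, this should give 18 without light or titanium. The fallback sets out from 9 (with 16) and returns to the route at 18.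

Step 19. Enolisation and addition of a boron enolate whose α-carbon sits on a quaternary centre may be too slow, so that 21 is recovered or the aldolate reverts. Fallback: substrate control with a smaller, more reactive lithium enolate held in a ring. Reduction of 25 with LiBH4 (the lithium carboxylate is not reduced) and acidification should give the hydroxy lactone F2. Silylation (TMSOTf, 2,6-lutidine) gives the silyl ether F3, and LiN(iPr)2 in THF at −78 °C forms the lithium enolate F4. F4 is expected to add to 21 on the face anti to the benzyl group (the smaller silyloxy group being syn), giving the lactone aldol adduct F5 as a mixture of carbinol epimers; this facial preference is itself the uncertain point of the fallback. LiAlH4 then gives the silylated heptaol F6, and CSA in CH2Cl2/MeOH both removes the silyl group and closes the oxolane, the carbinol epimers converging through the benzylic cation. The fallback sets out from 25 (with 21) and returns at 32.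

Step 21. The oxolane, once formed, can re-ionise at C2f and the cation can be captured irreversibly by ring D (Friedel–Crafts closure to a second aryltetralin). Intermolecular ethers can also form among the seven hydroxyls. Fallback: ionisation by acid is replaced by quinone methide formation under neutral conditions. Hydrogenolysis of 31 (H2, Pd/C, EtOAc/MeOH, stopped after four equivalents) should give the free tetraphenol F7. On gentle warming in aqueous acetonitrile buffered at pH 7, the 4-hydroxybenzylic alcohol of ring B loses water to the p-quinone methide F8. The C5f hydroxyl adds to F8 5-exo in a 1,6-fashion, with the aryl group trans to the C3f substituent, to give 33 directly. The fallback sets out from 31 and returns at 33.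

**Further compounds**

F1 | step 12 | hydroxy sulfone: 1-aryl-3-hydroxy-1,3-dihydrobenzo[c]thiophene 2,2-dioxide from 9 (5-benzyloxy-6-methoxy on the benzo ring, aryl being ring C of 9; racemic, hydroxyl and aryl cis) | OC1c2cc(OC)c(OCc3ccccc3)cc2C(c2cc(OC)c(OCc3ccccc3)c(c2)-c2cc(cc(OC)c2OCc2ccccc2)C2OCCO2)S1(=O)=O
F2 | step 19 | (4S)-4-{[3-(benzyloxy)-4-methoxyphenyl]methyl}-4-hydroxyoxolan-2-one | O=C1C[C@@](O)(Cc2ccc(OC)c(OCc3ccccc3)c2)CO1
F3 | step 19 | trimethylsilyl ether of F2 | O=C1C[C@@](O[Si](C)(C)C)(Cc2ccc(OC)c(OCc3ccccc3)c2)CO1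
F4 | step 19 | lithium enolate of F3 | [Li+].[O-]C1=C[C@@](O[Si](C)(C)C)(Cc2ccc(OC)c(OCc3ccccc3)c2)CO1
F5 | step 19 | lactone aldol adduct of F4 with 21 (new bond cis to the silyloxy group; both carbinol epimers) | COc1cc(cc(c1OCc1ccccc1)-c1cc(cc(OC)c1OCc1ccccc1)[C@H]1c2cc(OCc3ccccc3)c(OC)cc2C[C@]2(O[C@H](C(C)(C)C)OC2=O)[C@@H]1COC(=O)C(C)(C)C)C(O)[C@H]1C(=O)OC[C@]1(O[Si](C)(C)C)Cc1ccc(OC)c(OCc2ccccc2)c1
F6 | step 19 | C4f-O-trimethylsilyl heptaol (31 with the tertiary side-chain hydroxyl silylated; both carbinol epimers) | COc1cc(cc(c1OCc1ccccc1)-c1cc(cc(OC)c1OCc1ccccc1)[C@H]1c2cc(OCc3ccccc3)c(OC)cc2C[C@@](O)(CO)[C@@H]1CO)C(O)[C@@H](CO)[C@](O[Si](C)(C)C)(CO)Cc1ccc(OC)c(OCc2ccccc2)c1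
F7 | step 21 | debenzylated heptaol (31 with four free phenols) | COc1cc(cc(c1O)-c1cc(cc(OC)c1O)[C@H]1c2cc(O)c(OC)cc2C[C@@](O)(CO)[C@@H]1CO)[C@@H](O)[C@@H](CO)[C@](O)(CO)Cc1ccc(OC)c(O)c1
F8 | step 21 | ring B p-quinone methide from F7 (exocyclic C=C at C2f) | COC1=CC(=C[C@@H](CO)[C@](O)(CO)Cc2ccc(OC)c(O)c2)C=C(C1=O)c1cc(cc(OC)c1O)[C@H]1c2cc(O)c(OC)cc2C[C@@](O)(CO)[C@@H]1CO
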